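84.0 % is the figure to take over at the bench: it is the coupling count, the partner that reached substrate per substrate charged, taken as target + side product/2 and averaged over the alpha readings from 12.0 h on.

| flask | substrate | partner | remark | time |
|---|---|---|---|---|
| alpha | 0.095 M | 0.19 M | run made earlier |  |
| theta | 0.095 M | 0.29 M | run made earlier |  |
| violet | 0.095 M | 0.190 M (fed, over 8.0 h) | all else is in the flask from the start; the feed brings no volume worth counting | 40 h |
| amber | 0.095 M (fed, over 8.0 h) | 0.190 M | all else is in the flask from the start; the feed brings no volume worth counting | 40 h |
| teal | 0.095 M | 0.190 M | everything together at the start | 40 h |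
| green | 0.095 M | 0.190 M (in portions, 3, over 8.0 h) | first portion at the start, last at 8.0 h | 40 h |

| run | time / h | target / % | side product / % |
|---|---|---|---|
| alpha | 1.50 | 76 | 13 |
| alpha | 5.00 | 68 | 19 |
| alpha | 8.00 | 74 | 32 |
| alpha | 12.0 | 71 | 26 |
| alpha | 20.0 | 69 | 32 |
| alpha | 25.0 | 68 | 30 |
| theta | 0.667 | 73 | 7 |
| theta | 1.33 | 78 | 11 |
| theta | 2.00 | 81 | 15 |
| theta | 2.50 | 84 | 10 |
| theta | 3.00 | 85 | 11 |
| theta | 4.00 | 79 | 13 |

(readings scatter by 2 percentage points)

- percent here means substrate units held: one side product counts as two
- the numbers in the tables scatter with a standard deviation of 2 percentage points
- steps thought possible: substrate + partner -> target; partner -> decomposed reagent; substrate + target -> side product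

- the flask with the highest share of target in target plus side product ("all alike" if they lie within 1.5 percentage points) (violet / amber / teal / green / all alike)
- share of target in target plus side product at the end, violet
- share of target in target plus side product at the end, amber
- share of target in target plus side product at the end, teal
- share of target in target plus side product at the end, green

A target holds one partner and one substrate, while a side product holds one partner and two substrates, so with substrate used up the share of target equals 2 × count − 100 %. Alpha's late readings sum to 98.7 %, so the rule applies there, and teal, which has alpha's charges, should by my reckoning end near 68.0 %. Alpha's count takes up 42.0 % of the partner charge, which stands at 2.00 to one against the substrate charge. The count is what must not be lowered, since each point lost costs two points of share, and under 50.0 % substrate must remain, at least 100 % − 2 × count. The dosed flasks have no readings, so I give them no number.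

The forecast puts teal first, with violet 58 %, amber 25 %, teal 70 % and green 50 %, and says of amber “partner decays before substrate arrives, and late substrate eats target”. With substrate used up, its amber share would ask a count of 62.5 %.

The flasks end at violet 47.9 %, amber 2.00 %, teal 67.8 % and green 42.8 %, so teal leads.

    substrate + partner → target, rate k1*[substrate]^1.5*[partner] (k = 59.0 /M^1.5/h)
    partner → decomposed reagent (k = 0.430 /h)
    substrate + target → side product (k = 2.40 /M/h)

Teal's count is 83.9 %, beside the 84.0 % read from alpha. Amber's count is 33.8 %, under the line, and its floor of 32.4 % compares with 33.8 % of substrate at 40.0 h and 32.5 % at 400 h. The neighbouring flask, which is amber with 0.32 M of partner, counts 45.5 %, still under the line, so its floor is 9.00 %; at 40.0 h it holds 15.3 % of substrate and its share of target is 7.39 %.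

All runs are simulated for an exercise, noise included.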